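**Retrosynthetic overview**

1. Target 13 is (3R)-8-acetyl-5-geranyloxy-7-hydroxy-2,2-dimethylchroman-3-ol; its C3 carbinol is traced back to chroman-3-one 11 (CBS reduction), and 11 to 3-nitro-2H-chromene 9, where the nitro group is a temporary activating group and oxygen surrogate at C3.
2. Key disconnection: the pyran ring is cut at C3–C4 and O1–C2, giving salicylaldehyde 5 (C4 at the aldehyde level) and 2-methyl-1-nitropropene 6 (C2, C3 and both methyl groups); forward, a reversible oxa-Michael addition makes the hindered O1–C2 ether and the resulting C3 nitronate closes the ring through the C3–C4 bond.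
3. Enabling feature: in the pyran ring, C4 is a benzylic carbon on the benzene ring ortho to phenolic O1, C2 is a fully substituted carbon on O1, and C3 between them bears a heteroatom; with O5 already blocked as the geranyl ether, O1–H is the only hydroxyl ortho to the aldehyde, so the pyran ring can fuse in one way only.
4. Ring order: the benzene ring is bought (phloroacetophenone 1) and dressed in two steps on C2v-symmetric intermediates (O-geranylation, formylation); the pyran ring is the only ring made, in step 3.

Key step: step 3

Remark: 2-methyl-1-nitroprop-1-ene 6 is taken as a purchasable reagent, and phloroacetophenone 1 is used in anhydrous form. Geranyl = (2E)-3,7-dimethylocta-2,6-dien-1-yl.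

**Step 1**
Reactants: 1 2',4',6'-trihydroxyacetophenone; 2 geraniol
Product: 3 1-[4-(geranyloxy)-2,6-dihydroxyphenyl]ethanone
Conditions: PPh3, DIAD, THF, 0 °C to rt
Reagents that add atoms: none
Why: Mitsunobu etherification, in which only the 4-OH (para to the acetyl group, most acidic, not hydrogen-bonded to the carbonyl) should be alkylated by the geranyloxyphosphonium ion in an SN2 step that keeps the E-alkene, while the two chelated ortho-OH groups stay free and no stereocenter is formed.

**Step 2**
Reactants: 3 1-[4-(geranyloxy)-2,6-dihydroxyphenyl]ethanone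
Product: 5 3-acetyl-6-(geranyloxy)-2,4-dihydroxybenzaldehyde, via aryl iminium chloride 4 (not isolated)
Conditions: (chloromethylene)dimethyliminium chloride (1.2 equiv), MeCN, 0 °C to rt; then aq NaOAc, rt
Reagents that add atoms: (chloromethylene)dimethyliminium chloride, C[N+](C)=CCl.[Cl-]; water, O
Why: Vilsmeier–Haack formylation, in which the phloroglucinol-type ring of C2v-symmetric 3 should attack the chloroiminium ion at either of its two equivalent CH positions, so that a single regioisomer results with the new aldehyde carbon (future C4) between the geranyl ether and one chelated OH (future O1), the first formyl group deactivating the ring against a second attack.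

**Step 3**
Reactants: 5 3-acetyl-6-(geranyloxy)-2,4-dihydroxybenzaldehyde; 6 2-methyl-1-nitroprop-1-ene
Product: 9 1-[5-(geranyloxy)-7-hydroxy-2,2-dimethyl-3-nitro-2H-chromen-8-yl]ethanone, via oxa-Michael nitronate 7 (not isolated), via nitro-aldol adduct 8 (not isolated)
Conditions: 6 (3 equiv), DABCO (1 equiv), MeCN (minimal volume), 40 °C
Reagents that add atoms: none
Why: DABCO should deprotonate the phenols of 5, and the O1 phenoxide adds reversibly to the β-carbon of nitroalkene 6 (oxa-Michael), which builds the fully substituted C2–O1 ether and places a nitronate at C3 (7). This nitronate then attacks the neighbouring aldehyde carbon C4 in an intramolecular Henry (nitro-aldol) reaction that closes the pyran ring through the C3–C4 bond (8), and E1cB loss of water gives the conjugated nitrochromene 9 and makes the sequence irreversible. The closest known reaction type is the DABCO-mediated tandem oxa-Michael/Henry/dehydration of salicylaldehydes with conjugated nitroalkenes, β,β-dialkyl nitroalkenes included, to 3-nitro-2H-chromenes. The pyran ring closes in the 6-exo-trig mode, the nitronate carbon adding to the exocyclic C=O of the aldehyde. No stereocenter survives the step, since the two transient centres at C3 and C4 of 8 are erased by dehydration and C3 is set in step 5. The step needs regioselection between the two free phenols and chemoselection between aldehyde and acetyl carbonyl: only O1–H is ortho to the aldehyde because O5 already carries the geranyl group, adducts formed at O7 can only revert by retro-oxa-Michael because a Henry reaction onto the hindered, electron-rich acetyl ketone is unfavourable, and the final dehydration drains the equilibria into 9.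

**Step 4**
Reactants: 9 1-[5-(geranyloxy)-7-hydroxy-2,2-dimethyl-3-nitro-2H-chromen-8-yl]ethanone
Product: 11 8-acetyl-5-(geranyloxy)-7-hydroxy-2,2-dimethylchroman-3-one, via sodium nitronate 10 (not isolated)
Conditions: NaBH4, THF/MeOH, 0 °C; then aq TiCl3, NH4OAc (pH 5 to 6), rt
Reagents that add atoms: water, O
Why: Conjugate reduction followed by a buffered Nef reaction, in which hydride adds to the benzylic β-carbon C4 of the nitroalkene to give nitronate 10, trivalent titanium reduces this through the oxime to the imine, and hydrolysis should give ketone 11 with its oxygen coming from water, the near-neutral medium sparing the geranyl ether and the tertiary aryl ether.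

**Step 5**
Reactants: 11 8-acetyl-5-(geranyloxy)-7-hydroxy-2,2-dimethylchroman-3-one
Product: 13 1-[(3R)-5-(geranyloxy)-3,7-dihydroxy-2,2-dimethylchroman-8-yl]ethanone, via catechol borate ester 12 (not isolated)
Conditions: (S)-2-methyl-CBS-oxazaborolidine (20 mol%), catecholborane (2.5 equiv), toluene, −78 °C; then MeOH, aq NaHCO3
Reagents that add atoms: none
Why: Corey–Bakshi–Shibata reduction, in which the ketone should bind the oxazaborolidine boron with the quaternary C2 (large group) turned away from the catalyst and the C4 methylene (small group) toward it, so that hydride is delivered to the face giving the (3R)-alcohol (the same sense as the (S)-catalyst/(R)-alcohol outcome with tert-alkyl methyl ketones), while catecholborane at −78 °C should leave the trisubstituted geranyl alkenes and the chelated, electron-rich acetyl group untouched.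

**Compound list**

1 | 2',4',6'-trihydroxyacetophenone (phloroacetophenone) | CC(=O)c1c(O)cc(O)cc1O | starting material
2 | geraniol, (2E)-3,7-dimethylocta-2,6-dien-1-ol | OC/C=C(\C)CCC=C(C)C | starting material
3 | 1-[4-(geranyloxy)-2,6-dihydroxyphenyl]ethanone | CC(=O)c1c(O)cc(OC/C=C(\C)CCC=C(C)C)cc1O | intermediate
4 | N-{[3-acetyl-6-(geranyloxy)-2,4-dihydroxyphenyl]methylidene}-N-methylmethanaminium chloride (aryl iminium chloride) | CC(=O)c1c(O)cc(OC/C=C(\C)CCC=C(C)C)c(C=[N+](C)C)c1O.[Cl-] | intermediate (not isolated)
5 | 3-acetyl-6-(geranyloxy)-2,4-dihydroxybenzaldehyde | CC(=O)c1c(O)cc(OC/C=C(\C)CCC=C(C)C)c(C=O)c1O | intermediate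
6 | 2-methyl-1-nitroprop-1-ene | CC(C)=C[N+](=O)[O-] | starting material
7 | nitronate of 3-acetyl-6-(geranyloxy)-4-hydroxy-2-[(2-methyl-1-nitropropan-2-yl)oxy]benzaldehyde (oxa-Michael nitronate) | CC(=O)c1c(O)cc(OC/C=C(\C)CCC=C(C)C)c(C=O)c1OC(C)(C)C=[N+]([O-])[O-] | intermediate (not isolated)
8 | 1-[5-(geranyloxy)-4,7-dihydroxy-2,2-dimethyl-3-nitrochroman-8-yl]ethanone, mixture of diastereomers (nitro-aldol adduct) | CC(=O)c1c(O)cc(OC/C=C(\C)CCC=C(C)C)c2c1OC(C)(C)C([N+](=O)[O-])C2O | intermediate (not isolated)
9 | 1-[5-(geranyloxy)-7-hydroxy-2,2-dimethyl-3-nitro-2H-chromen-8-yl]ethanone | CC(=O)c1c(O)cc(OC/C=C(\C)CCC=C(C)C)c2c1OC(C)(C)C([N+](=O)[O-])=C2 | intermediate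
10 | sodium nitronate of 1-[5-(geranyloxy)-7-hydroxy-2,2-dimethyl-3-nitrochroman-8-yl]ethanone | CC(=O)c1c(O)cc(OC/C=C(\C)CCC=C(C)C)c2c1OC(C)(C)C(=[N+]([O-])[O-])C2.[Na+] | intermediate (not isolated)
11 | 8-acetyl-5-(geranyloxy)-7-hydroxy-2,2-dimethylchroman-3-one | CC(=O)c1c(O)cc(OC/C=C(\C)CCC=C(C)C)c2c1OC(C)(C)C(=O)C2 | intermediate
12 | catechol borate ester of 13, 1-[(3R)-3-(1,3,2-benzodioxaborol-2-yloxy)-5-(geranyloxy)-7-hydroxy-2,2-dimethylchroman-8-yl]ethanone | CC(=O)c1c(O)cc(OC/C=C(\C)CCC=C(C)C)c2c1OC(C)(C)[C@H](OB3Oc4ccccc4O3)C2 | intermediate (not isolated)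
13 | 1-[(3R)-5-(geranyloxy)-3,7-dihydroxy-2,2-dimethylchroman-8-yl]ethanone | CC(=O)c1c(O)cc(OC/C=C(\C)CCC=C(C)C)c2c1OC(C)(C)[C@H](O)C2 | target

**Step count and risks**

Total step count: 5. Longest linear sequence: 5 steps (1 → 3 → 5 → 9 → 11 → 13).

Three steps most likely to fail:

Step 3. What may go wrong: the oxa-Michael addition of the hindered, doubly hydrogen-bonded O1 phenoxide to the β,β-disubstituted nitroalkene may be slow, so that base-induced deconjugation or oligomerisation of 6 outpaces ring closure. Fallback: setting out from 5, the same C3–C4 ring closure is run as an oxa-Michael/aldol condensation domino with 3-methylbut-2-enal (K2CO3, 1,4-dioxane, reflux), in which the enolate carbon C3 attacks the aldehyde carbon C4, to give 8-acetyl-5-(geranyloxy)-7-hydroxy-2,2-dimethyl-2H-chromene-3-carbaldehyde F1. Pinnick oxidation (NaClO2, NaH2PO4, 2-methylbut-2-ene, t-BuOH/H2O) should then give 8-acetyl-5-(geranyloxy)-7-hydroxy-2,2-dimethyl-2H-chromene-3-carboxylic acid F2. Diphenylphosphoryl azide and Et3N in toluene convert it into the acyl azide F3, which on warming should undergo Curtius rearrangement to the vinyl isocyanate F4. Dilute aqueous HCl in THF hydrolyses this through the 3-amino-2H-chromene F5 to chroman-3-one 11, where the route is rejoined.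

Step 5. What may go wrong: facial selectivity may erode if the aryloxy oxygen on C2 competes for boron, and the acetyl group may be partly reduced. Fallback: setting out from 11, NaBH4 in MeOH at 0 °C reduces the C3 ketone without facial control to the racemic alcohol, that is 13 together with its (3S)-enantiomer F6. Preparative chromatography on a chiral stationary phase (amylose tris(3,5-dimethylphenylcarbamate), supercritical CO2/MeOH) then separates the two, and the route is rejoined at 13.

Step 2. What may go wrong: the HCl released may cleave or cyclise the geranyl ether, or the chloroiminium reagent may attack the acetyl methyl group (chromone formation) instead of formylating the ring cleanly. Fallback: setting out from 3, a non-acidic magnesium-phenoxide-directed ortho-formylation is used (MgCl2, Et3N, paraformaldehyde, MeCN, reflux). The magnesium phenoxide delivers formaldehyde to the adjacent ring carbon to give 1-[4-(geranyloxy)-2,6-dihydroxy-3-(hydroxymethyl)phenyl]ethanone F7, which in the same flask transfers hydride to a second formaldehyde and arrives at aldehyde 5.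

**Further compounds**

F1 | step 3 | 8-acetyl-5-(geranyloxy)-7-hydroxy-2,2-dimethyl-2H-chromene-3-carbaldehyde | CC(=O)c1c(O)cc(OC/C=C(\C)CCC=C(C)C)c2c1OC(C)(C)C(C=O)=C2
F2 | step 3 | 8-acetyl-5-(geranyloxy)-7-hydroxy-2,2-dimethyl-2H-chromene-3-carboxylic acid | CC(=O)c1c(O)cc(OC/C=C(\C)CCC=C(C)C)c2c1OC(C)(C)C(C(=O)O)=C2
F3 | step 3 | 8-acetyl-5-(geranyloxy)-7-hydroxy-2,2-dimethyl-2H-chromene-3-carbonyl azide | CC(=O)c1c(O)cc(OC/C=C(\C)CCC=C(C)C)c2c1OC(C)(C)C(C(=O)N=[N+]=[N-])=C2
F4 | step 3 | 1-[5-(geranyloxy)-7-hydroxy-3-isocyanato-2,2-dimethyl-2H-chromen-8-yl]ethanone | CC(=O)c1c(O)cc(OC/C=C(\C)CCC=C(C)C)c2c1OC(C)(C)C(N=C=O)=C2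
F5 | step 3 | 1-[3-amino-5-(geranyloxy)-7-hydroxy-2,2-dimethyl-2H-chromen-8-yl]ethanone | CC(=O)c1c(O)cc(OC/C=C(\C)CCC=C(C)C)c2c1OC(C)(C)C(N)=C2
F6 | step 5 | 1-[(3S)-5-(geranyloxy)-3,7-dihydroxy-2,2-dimethylchroman-8-yl]ethanone | CC(=O)c1c(O)cc(OC/C=C(\C)CCC=C(C)C)c2c1OC(C)(C)[C@@H](O)C2
F7 | step 2 | 1-[4-(geranyloxy)-2,6-dihydroxy-3-(hydroxymethyl)phenyl]ethanone | CC(=O)c1c(O)cc(OC/C=C(\C)CCC=C(C)C)c(CO)c1O
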